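The eleven-membered carbocycle (C1 = methylidene carbon, C5 = carboxyl-bearing alkene carbon, C7 = angelate carbinol, C11 = free carbinol) holds a 1,5-diene, CH2=C1–C2–C3–C4=C5, whose C2–C3 bond joins two allylic carbons, the allyl unit about C1 being symmetrical. The route cuts that bond: a zerovalent-palladium allyl–allyl coupling of a C3 allylic methyl carbonate and a C2 allylstannane closes the ring and completes the diene in one operation without touching a stereocentre. Its acyclic precursor already carries C7 (S, angelate), C11 (S, silyl ether) and the E-enoate as a SEM ester, and is built linearly from 2,2-dimethylpent-4-enal.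

Key step: step 14

Remark: ring numbers C1–C11 are used for the corresponding atoms of all intermediates; the target is read as 7S,11S, E at C4=C5 (C3 cis to C6) and Z in the angelate; α-isocupreine is assumed to be on hand (one step from quinine with CF3SO3H).

Step 1
Reactants: 1 2,2-dimethylpent-4-enal; 2 (methoxymethyl)triphenylphosphonium chloride
Product: 4 1-methoxy-3,3-dimethylhexa-1,5-diene (E/Z mixture), via phosphorus ylide 3 (not isolated)
Conditions: KOtBu, THF, 0 °C; then 1, 0 °C → rt
Reagents that add atoms: none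
Why: Wittig olefination of the non-enolisable aldehyde with the methoxymethylene ylide should add the future C11 as a masked aldehyde carbon, the enol ether geometry being irrelevant.

Step 2
Reactants: 4 1-methoxy-3,3-dimethylhexa-1,5-diene
Product: 5 3,3-dimethylhex-5-enal
Conditions: 2 M aq. HCl, THF, rt
Reagents that add atoms: water, O
Why: Acid hydrolysis of the enol ether (oxocarbenium ion, hemiacetal) should free the homologated C11 aldehyde while the isolated C6=C7 alkene stays inert.

Step 3
Reactants: 5 3,3-dimethylhex-5-enal; 6 1,1,1,3,3,3-hexafluoropropan-2-yl prop-2-enoate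
Product: 7 1,1,1,3,3,3-hexafluoropropan-2-yl (3S)-3-hydroxy-5,5-dimethyl-2-methylideneoct-7-enoate
Conditions: α-isocupreine (0.1 equiv), DMF, −55 °C
Reagents that add atoms: none
Why: Morita–Baylis–Hillman reaction of the activated acrylate forms C11–C1, and the quinine-derived amine–phenol catalyst should set C11 as S under catalyst control (its pseudoenantiomer β-isocupreidine is known to give the R series, which would be wrong here).

Step 4
Reactants: 7 the 11S Baylis–Hillman adduct
Product: 8 1,1,1,3,3,3-hexafluoropropan-2-yl (3S)-3-[(tert-butyldimethylsilyl)oxy]-5,5-dimethyl-2-methylideneoct-7-enoate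
Conditions: TBSOTf, 2,6-lutidine, CH2Cl2, −78 → 0 °C
Reagents that add atoms: tert-butyldimethylsilyl trifluoromethanesulfonate, CC(C)(C)[Si](C)(C)OS(=O)(=O)C(F)(F)F
Why: Silylation of the secondary allylic alcohol gives a C11 protecting group that zerovalent palladium cannot ionise later, which an ester at this position next to the allylmetal unit could not guarantee.

Step 5
Reactants: 8 the silyl ether
Product: 9 1,1,1,3,3,3-hexafluoropropan-2-yl (3S)-3-[(tert-butyldimethylsilyl)oxy]-5,5-dimethyl-2-methylidene-6-(oxiran-2-yl)hexanoate (both C7 epimers)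
Conditions: mCPBA, NaHCO3, CH2Cl2, 0 °C → rt
Reagents that add atoms: 3-chloroperoxybenzoic acid, OOC(=O)c1cccc(Cl)c1
Why: Prilezhaev epoxidation should touch only the isolated C6=C7 alkene because the acrylate alkene is electron-poor; C7 is formed without facial control and is corrected in step 6.

Step 6
Reactants: 9 the epoxide mixture
Product: 10 1,1,1,3,3,3-hexafluoropropan-2-yl (3S)-3-[(tert-butyldimethylsilyl)oxy]-5,5-dimethyl-2-methylidene-6-[(2S)-oxiran-2-yl]hexanoate
Conditions: (S,S)-(salen)Co(OAc) (1 mol%; salen = N,N'-bis(3,5-di-tert-butylsalicylidene)cyclohexane-1,2-diaminate), H2O (0.55 equiv), THF, 0 °C → rt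
Reagents that add atoms: none
Why: Hydrolytic kinetic resolution: the (S,S) cobalt catalyst should hydrolyse the 7R epoxide to the diol and leave the 7S epoxide, catalyst control overriding the remote C11 centre.

Step 7
Reactants: 10 the 7S,11S epoxy ester
Product: 11 (3S)-3-[(tert-butyldimethylsilyl)oxy]-5,5-dimethyl-2-methylidene-6-[(2S)-oxiran-2-yl]hexan-1-ol
Conditions: i-Bu2AlH (2.5 equiv), CH2Cl2, −78 °C; aq. potassium sodium tartrate
Reagents that add atoms: none
Why: Hydride 1,2-reduction of the activated ester gives the C2 allylic alcohol, the epoxide and silyl ether being inert to i-Bu2AlH at −78 °C.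

Step 8
Reactants: 11 the allylic alcohol
Product: 13 tributyl{(3S)-3-[(tert-butyldimethylsilyl)oxy]-5,5-dimethyl-2-methylidene-6-[(2S)-oxiran-2-yl]hexyl}stannane, via allylic mesylate 12 (not isolated)
Conditions: n-BuLi (1.0 equiv), THF, −78 °C; MsCl; then Bu3SnLi (from Bu3SnH and LiN(i-Pr)2), −78 °C
Reagents that add atoms: methanesulfonyl chloride, CS(=O)(=O)Cl (atoms in 12 only); tributylstannyllithium, [Li][Sn](CCCC)(CCCC)CCCC
Why: Nucleophilic substitution of the primary allylic mesylate by the stannyl anion (SN2 or SN2′, identical for this 2-substituted allyl unit) is far faster at −78 °C than epoxide opening, so tin goes in before any ester is present.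

Step 9
Reactants: 13 the epoxy allylstannane; 14 triethyl phosphonoacetate
Product: 15 diethyl [(5S)-5-{(4S)-4-[(tert-butyldimethylsilyl)oxy]-2,2-dimethyl-5-[(tributylstannyl)methyl]hex-5-en-1-yl}-2-oxooxolan-3-yl]phosphonate (both C5 epimers)
Conditions: NaH, DME, 65 °C; aq. NH4Cl
Reagents that add atoms: none
Why: SN2 opening of the epoxide at terminal C6 by the sodium phosphonoacetate and lactonisation of the γ-hydroxy ester on work-up forms C5–C6 with C7 untouched (7S kept), the temperature being held below that of the competing cyclopropanation; the C5 centre is lost in step 10.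

Step 10
Reactants: 15 the phosphono lactone; 16 2-oxoethyl benzoate
Product: 17 2-[(3E,5S)-5-{(4S)-4-[(tert-butyldimethylsilyl)oxy]-2,2-dimethyl-5-[(tributylstannyl)methyl]hex-5-en-1-yl}-2-oxooxolan-3-ylidene]ethyl benzoate
Conditions: KOtBu, THF, 0 °C; then 16, −78 → 0 °C
Reagents that add atoms: none
Why: Horner–Wadsworth–Emmons olefination of the α-phosphono lactone should give mainly the E alkylidene lactone (C3 trans to the carbonyl, cis to C6), which is the ring geometry of the target enoate.

Step 11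
Reactants: 17 the alkylidene lactone
Product: 19 [2-(trimethylsilyl)ethoxy]methyl (2E,4S,8S)-8-[(tert-butyldimethylsilyl)oxy]-4-hydroxy-2-(2-hydroxyethylidene)-6,6-dimethyl-9-methylidene-10-(tributylstannyl)decanoate, via lithium carboxylate 18 (not isolated)
Conditions: LiOH, THF–H2O, 0 °C → rt; NaH2PO4 to pH 8, evaporate; SEMCl (excess), DMF, 0 °C
Reagents that add atoms: lithium hydroxide, [Li+].[OH-]; 2-(trimethylsilyl)ethoxymethyl chloride, C[Si](C)(C)CCOCCl
Why: Saponification opens the lactone and removes the benzoate, and O-alkylation of the carboxylate salt esterifies it without ever forming the free γ-hydroxy acid, which would relactonise; the neutral hydroxyls are not alkylated without added base.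

Step 12
Reactants: 19 the C3,C7 diol SEM ester
Product: 20 [2-(trimethylsilyl)ethoxy]methyl (2E,4S,8S)-8-[(tert-butyldimethylsilyl)oxy]-4-hydroxy-2-{2-[(methoxycarbonyl)oxy]ethylidene}-6,6-dimethyl-9-methylidene-10-(tributylstannyl)decanoate
Conditions: ClCO2Me (1.1 equiv), pyridine, CH2Cl2, −30 °C
Reagents that add atoms: methyl chloroformate, COC(=O)Cl
Why: Chemoselective acylation of the primary allylic C3 hydroxyl over the hindered secondary C7 hydroxyl installs the leaving group for the key step.

Step 13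
Reactants: 20 the C3 carbonate; 21 angelic acid
Product: 23 [2-(trimethylsilyl)ethoxy]methyl (2E,4S,8S)-8-[(tert-butyldimethylsilyl)oxy]-2-{2-[(methoxycarbonyl)oxy]ethylidene}-6,6-dimethyl-9-methylidene-4-{[(2Z)-2-methylbut-2-enoyl]oxy}-10-(tributylstannyl)decanoate, via mixed anhydride 22 (not isolated)
Conditions: 21, 2,4,6-Cl3C6H2COCl, Et3N, toluene, rt; then 20, DMAP (0.2 equiv), rt → 40 °C
Reagents that add atoms: 2,4,6-trichlorobenzoyl chloride, O=C(Cl)c1c(Cl)cc(Cl)cc1Cl (atoms in 22 only)
Why: Yamaguchi esterification acylates the C7 hydroxyl with retention of configuration, and the mild base and temperature are chosen to limit Z-to-E isomerisation of the angeloyl group and lactonisation of the γ-hydroxy ester.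

Step 14
Reactants: 23 the allylstannane allylic carbonate
Product: 24 [2-(trimethylsilyl)ethoxy]methyl (1E,6S,10S)-6-[(tert-butyldimethylsilyl)oxy]-8,8-dimethyl-5-methylidene-10-{[(2Z)-2-methylbut-2-enoyl]oxy}cycloundec-1-ene-1-carboxylate
Conditions: Pd(PPh3)4 (10 mol%), THF, 50 °C, slow addition to 0.002 M
Reagents that add atoms: none
Why: Zerovalent palladium ionises the C3 allylic methyl carbonate to an η3-allyl complex spanning C3–C4–C5 with loss of CO2 and methoxide, methoxide attacks tin and passes the 2-substituted allyl group to palladium, and reductive elimination from the bis(allyl)palladium joins C2 to C3. The closest known reaction type is the palladium-catalysed coupling of allylic carbonates or acetates with allylstannanes, which has been used intramolecularly to close eleven-membered 1,5-dienes of the humulene type. The eleven-membered ring closes terminus to terminus: bond formation at C3 leaves C4=C5 inside the ring (formally 11-endo with respect to the C3–C5 allyl unit, the alternative at C5 being 9-exo) and C1=CH2 exocyclic, and because the C1 allyl unit is symmetrical either CH2 terminus gives the same product. No stereocentre is formed; C7 and C11 are spectators, the C11 silyl ether cannot ionise and the C7 angelate is only homoallylic. The step needs coupling at C3 and not C5 with the enoate geometry kept (C3 cis to C6): the fully substituted, ester-bearing C5 terminus, the conjugation regained in the product and the preference of the ester for the syn position of the allyl complex all favour this, and high dilution suppresses oligomers.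

Step 15
Reactants: 24 the protected macrocycle
Product: 25 (1E,6S,10S)-6-hydroxy-8,8-dimethyl-5-methylidene-10-{[(2Z)-2-methylbut-2-enoyl]oxy}cycloundec-1-ene-1-carboxylic acid (CNP0263820.1)
Conditions: 48% aq. HF, MeCN, 0 °C → rt
Reagents that add atoms: none
Why: Acidic fluoride cleaves the C11 silyl ether and hydrolyses the acyloxymethyl acetal of the SEM ester in one non-basic operation, which should spare the angelate, the enoic acid and the allylic alcohol.

Compound list
1 | 2,2-dimethylpent-4-enal | C=CCC(C)(C)C=O | starting material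
2 | (methoxymethyl)triphenylphosphonium chloride | [Cl-].COC[P+](c1ccccc1)(c1ccccc1)c1ccccc1 | starting material
3 | (methoxymethylidene)triphenylphosphorane | COC=P(c1ccccc1)(c1ccccc1)c1ccccc1 | intermediate
4 | 1-methoxy-3,3-dimethylhexa-1,5-diene (E/Z mixture) | COC=CC(C)(C)CC=C | intermediate
5 | 3,3-dimethylhex-5-enal | O=CCC(C)(C)CC=C | intermediate
6 | 1,1,1,3,3,3-hexafluoropropan-2-yl prop-2-enoate | C=CC(=O)OC(C(F)(F)F)C(F)(F)F | starting material
7 | 1,1,1,3,3,3-hexafluoropropan-2-yl (3S)-3-hydroxy-5,5-dimethyl-2-methylideneoct-7-enoate | C=CCC(C)(C)C[C@H](O)C(=C)C(=O)OC(C(F)(F)F)C(F)(F)F | intermediate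
8 | 1,1,1,3,3,3-hexafluoropropan-2-yl (3S)-3-[(tert-butyldimethylsilyl)oxy]-5,5-dimethyl-2-methylideneoct-7-enoate | C=CCC(C)(C)C[C@H](O[Si](C)(C)C(C)(C)C)C(=C)C(=O)OC(C(F)(F)F)C(F)(F)F | intermediate
9 | 1,1,1,3,3,3-hexafluoropropan-2-yl (3S)-3-[(tert-butyldimethylsilyl)oxy]-5,5-dimethyl-2-methylidene-6-(oxiran-2-yl)hexanoate (both oxirane epimers) | C1OC1CC(C)(C)C[C@H](O[Si](C)(C)C(C)(C)C)C(=C)C(=O)OC(C(F)(F)F)C(F)(F)F | intermediate
10 | 1,1,1,3,3,3-hexafluoropropan-2-yl (3S)-3-[(tert-butyldimethylsilyl)oxy]-5,5-dimethyl-2-methylidene-6-[(2S)-oxiran-2-yl]hexanoate | C1O[C@H]1CC(C)(C)C[C@H](O[Si](C)(C)C(C)(C)C)C(=C)C(=O)OC(C(F)(F)F)C(F)(F)F | intermediate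
11 | (3S)-3-[(tert-butyldimethylsilyl)oxy]-5,5-dimethyl-2-methylidene-6-[(2S)-oxiran-2-yl]hexan-1-ol | C1O[C@H]1CC(C)(C)C[C@H](O[Si](C)(C)C(C)(C)C)C(=C)CO | intermediate
12 | (3S)-3-[(tert-butyldimethylsilyl)oxy]-5,5-dimethyl-2-methylidene-6-[(2S)-oxiran-2-yl]hexyl methanesulfonate | C1O[C@H]1CC(C)(C)C[C@H](O[Si](C)(C)C(C)(C)C)C(=C)COS(C)(=O)=O | intermediate
13 | tributyl{(3S)-3-[(tert-butyldimethylsilyl)oxy]-5,5-dimethyl-2-methylidene-6-[(2S)-oxiran-2-yl]hexyl}stannane | CCCC[Sn](CCCC)(CCCC)CC(=C)[C@@H](O[Si](C)(C)C(C)(C)C)CC(C)(C)C[C@H]1CO1 | intermediate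
14 | triethyl phosphonoacetate | CCOC(=O)CP(=O)(OCC)OCC | starting material
15 | diethyl [(5S)-5-{(4S)-4-[(tert-butyldimethylsilyl)oxy]-2,2-dimethyl-5-[(tributylstannyl)methyl]hex-5-en-1-yl}-2-oxooxolan-3-yl]phosphonate (both C3 epimers of the lactone) | CCCC[Sn](CCCC)(CCCC)CC(=C)[C@@H](O[Si](C)(C)C(C)(C)C)CC(C)(C)C[C@H]1CC(P(=O)(OCC)OCC)C(=O)O1 | intermediate
16 | 2-oxoethyl benzoate | O=CCOC(=O)c1ccccc1 | starting material
17 | 2-[(3E,5S)-5-{(4S)-4-[(tert-butyldimethylsilyl)oxy]-2,2-dimethyl-5-[(tributylstannyl)methyl]hex-5-en-1-yl}-2-oxooxolan-3-ylidene]ethyl benzoate | CCCC[Sn](CCCC)(CCCC)CC(=C)[C@@H](O[Si](C)(C)C(C)(C)C)CC(C)(C)C[C@H]1C/C(=C\COC(=O)c2ccccc2)C(=O)O1 | intermediate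
18 | lithium (2E,4S,8S)-8-[(tert-butyldimethylsilyl)oxy]-4-hydroxy-2-(2-hydroxyethylidene)-6,6-dimethyl-9-methylidene-10-(tributylstannyl)decanoate | CCCC[Sn](CCCC)(CCCC)CC(=C)[C@@H](O[Si](C)(C)C(C)(C)C)CC(C)(C)C[C@H](O)C/C(C(=O)[O-])=C\CO.[Li+] | intermediate
19 | [2-(trimethylsilyl)ethoxy]methyl (2E,4S,8S)-8-[(tert-butyldimethylsilyl)oxy]-4-hydroxy-2-(2-hydroxyethylidene)-6,6-dimethyl-9-methylidene-10-(tributylstannyl)decanoate | CCCC[Sn](CCCC)(CCCC)CC(=C)[C@@H](O[Si](C)(C)C(C)(C)C)CC(C)(C)C[C@H](O)C/C(C(=O)OCOCC[Si](C)(C)C)=C\CO | intermediate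
20 | [2-(trimethylsilyl)ethoxy]methyl (2E,4S,8S)-8-[(tert-butyldimethylsilyl)oxy]-4-hydroxy-2-{2-[(methoxycarbonyl)oxy]ethylidene}-6,6-dimethyl-9-methylidene-10-(tributylstannyl)decanoate | CCCC[Sn](CCCC)(CCCC)CC(=C)[C@@H](O[Si](C)(C)C(C)(C)C)CC(C)(C)C[C@H](O)C/C(C(=O)OCOCC[Si](C)(C)C)=C\COC(=O)OC | intermediate
21 | angelic acid, (2Z)-2-methylbut-2-enoic acid | C/C=C(/C)C(=O)O | starting material
22 | (2Z)-2-methylbut-2-enoic 2,4,6-trichlorobenzoic anhydride | C/C=C(/C)C(=O)OC(=O)c1c(Cl)cc(Cl)cc1Cl | intermediate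
23 | [2-(trimethylsilyl)ethoxy]methyl (2E,4S,8S)-8-[(tert-butyldimethylsilyl)oxy]-2-{2-[(methoxycarbonyl)oxy]ethylidene}-6,6-dimethyl-9-methylidene-4-{[(2Z)-2-methylbut-2-enoyl]oxy}-10-(tributylstannyl)decanoate | CCCC[Sn](CCCC)(CCCC)CC(=C)[C@@H](O[Si](C)(C)C(C)(C)C)CC(C)(C)C[C@H](OC(=O)/C(C)=C\C)C/C(C(=O)OCOCC[Si](C)(C)C)=C\COC(=O)OC | intermediate
24 | [2-(trimethylsilyl)ethoxy]methyl (1E,6S,10S)-6-[(tert-butyldimethylsilyl)oxy]-8,8-dimethyl-5-methylidene-10-{[(2Z)-2-methylbut-2-enoyl]oxy}cycloundec-1-ene-1-carboxylate | C=C1CC/C=C(/C(=O)OCOCC[Si](C)(C)C)C[C@@H](OC(=O)/C(C)=C\C)CC(C)(C)C[C@@H]1O[Si](C)(C)C(C)(C)C | intermediate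
25 | (1E,6S,10S)-6-hydroxy-8,8-dimethyl-5-methylidene-10-{[(2Z)-2-methylbut-2-enoyl]oxy}cycloundec-1-ene-1-carboxylic acid | C=C1CC/C=C(/C(=O)O)C[C@@H](OC(=O)/C(C)=C\C)CC(C)(C)C[C@@H]1O | target

Total step count: 15. Longest linear sequence: 15 steps (from 1).

Steps most likely to fail

Step 14. Ring closure may lose out to oligomerisation, to carbon–carbon bond formation at C5, to β-hydride loss from the allylpalladium intermediate, or the enoate geometry may scramble by syn–anti exchange. The fallback sets out from 23 and returns at 24. Iodine in CH2Cl2 at −78 °C cleaves the carbon–tin bond of 23 (SE2′ on the symmetrical allyl unit) and gives the C2 allylic iodide F1. Stoichiometric zerovalent nickel, Ni(cod)2 in DMF under high dilution, then inserts into the allylic C–I and C–O(carbonate) bonds, and reductive coupling of the two allylnickel termini should close the same C2–C3 bond to give 24. This replaces the nucleophile–electrophile cross-coupling by a reductive coupling of two allylic electrophiles.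

Step 3. The amine-catalysed addition may stall with the β,β-disubstituted aldehyde or give insufficient enantioselectivity at C11. The fallback sets out from 5 and returns at 11.
- 2-Bromo-3-[(4-methoxybenzyl)oxy]prop-1-ene (from 2,3-dibromopropene and 4-methoxybenzyl alcohol, NaH) is lithiated (t-BuLi, Et2O, −78 °C) and added to 5 to give the racemic allylic alcohol F2.
- DMP oxidation gives the enone F3, whose electron-poor alkene lets mCPBA epoxidise only C6=C7 to the racemic epoxy enone F4.
- Hydrolytic kinetic resolution with the same (S,S)-(salen)Co(OAc) leaves the 7S epoxy enone F5.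
- Corey–Bakshi–Shibata reduction with the (R)-2-methyl oxazaborolidine and catecholborane (toluene, −40 °C), the 2-substituted vinyl group acting as the large substituent, should give the 11S alcohol F6.
- TBSCl and imidazole in DMF give the silyl ether F7, and DDQ in buffered wet CH2Cl2 removes the 4-methoxybenzyl group to deliver 11.

Step 13. A slow acylation may allow the γ-hydroxy ester to lactonise with loss of the SEM group, and the angeloyl donor may isomerise from Z to E. The fallback sets out from 20 and returns at 23. The C7 hydroxyl is acylated at 0 °C with 2-[bis(2,2,2-trifluoroethoxy)phosphoryl]propanoic acid, N,N'-diisopropylcarbodiimide and catalytic DMAP, a fast coupling of an unhindered acid, to give the phosphonopropanoate F8. A Still–Gennari olefination of F8 with acetaldehyde (KN(SiMe3)2, 18-crown-6, THF, −78 °C) then builds the Z-configured 2-methylbut-2-enoate in place and gives 23.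

Further compounds
F1 | step 14 | [2-(trimethylsilyl)ethoxy]methyl (2E,4S,8S)-8-[(tert-butyldimethylsilyl)oxy]-9-(iodomethyl)-2-{2-[(methoxycarbonyl)oxy]ethylidene}-6,6-dimethyl-4-{[(2Z)-2-methylbut-2-enoyl]oxy}dec-9-enoate | ICC(=C)[C@@H](O[Si](C)(C)C(C)(C)C)CC(C)(C)C[C@H](OC(=O)/C(C)=C\C)C/C(C(=O)OCOCC[Si](C)(C)C)=C\COC(=O)OC
F2 | step 3 | 2-{[(4-methoxybenzyl)oxy]methyl}-5,5-dimethylocta-1,7-dien-3-ol (racemic) | C=CCC(C)(C)CC(O)C(=C)COCc1ccc(OC)cc1
F3 | step 3 | 2-{[(4-methoxybenzyl)oxy]methyl}-5,5-dimethylocta-1,7-dien-3-one | C=CCC(C)(C)CC(=O)C(=C)COCc1ccc(OC)cc1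
F4 | step 3 | 2-{[(4-methoxybenzyl)oxy]methyl}-5,5-dimethyl-6-(oxiran-2-yl)hex-1-en-3-one (racemic) | C1OC1CC(C)(C)CC(=O)C(=C)COCc1ccc(OC)cc1
F5 | step 3 | 2-{[(4-methoxybenzyl)oxy]methyl}-5,5-dimethyl-6-[(2S)-oxiran-2-yl]hex-1-en-3-one | C1O[C@H]1CC(C)(C)CC(=O)C(=C)COCc1ccc(OC)cc1
F6 | step 3 | (3S)-2-{[(4-methoxybenzyl)oxy]methyl}-5,5-dimethyl-6-[(2S)-oxiran-2-yl]hex-1-en-3-ol | C1O[C@H]1CC(C)(C)C[C@H](O)C(=C)COCc1ccc(OC)cc1
F7 | step 3 | tert-butyl{[(3S)-2-{[(4-methoxybenzyl)oxy]methyl}-5,5-dimethyl-6-[(2S)-oxiran-2-yl]hex-1-en-3-yl]oxy}dimethylsilane | C1O[C@H]1CC(C)(C)C[C@H](O[Si](C)(C)C(C)(C)C)C(=C)COCc1ccc(OC)cc1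
F8 | step 13 | [2-(trimethylsilyl)ethoxy]methyl (2E,4S,8S)-4-({2-[bis(2,2,2-trifluoroethoxy)phosphoryl]propanoyl}oxy)-8-[(tert-butyldimethylsilyl)oxy]-2-{2-[(methoxycarbonyl)oxy]ethylidene}-6,6-dimethyl-9-methylidene-10-(tributylstannyl)decanoate | CCCC[Sn](CCCC)(CCCC)CC(=C)[C@@H](O[Si](C)(C)C(C)(C)C)CC(C)(C)C[C@H](OC(=O)C(C)P(=O)(OCC(F)(F)F)OCC(F)(F)F)C/C(C(=O)OCOCC[Si](C)(C)C)=C\COC(=O)OC
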